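You have two flasks that differ in one amount: the midnight flask holds 4.3 mol% precatalyst and the summer flask 2.1 mol%, each with 10 mM starting material and 0.950 equiv reagent. The midnight flask is the one asked about.

| setting | midnight | summer | flask |
|---|---|---|---|
| starting material | 10 mM | 10 mM | 10 mM |
| reagent | 0.95 equiv | 0.95 equiv | 0.950 equiv |
| precatalyst | 4.3 mol% | 2.1 mol% | 4.3 mol% |
| remark | the very flask that is asked about, followed so far | run made earlier |  |

| run | time / min | product / % | starting material / % |
|---|---|---|---|
| midnight | 0.833 | 0.1 | 100.6 |
| midnight | 1.33 | 0.6 | 97.1 |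
| midnight | 2.00 | 1.5 | 94.7 |
| midnight | 3.00 | 4.8 | 93.4 |
| midnight | 4.00 | 6.1 | 91.8 |
| midnight | 6.00 | 11.5 | 86.9 |
| midnight | 10.0 | 20.0 | 79.1 |
| summer | 0.833 | 0.2 | 100.4 |
| summer | 2.00 | 2.7 | 97.8 |
| summer | 4.00 | 5.4 | 97.0 |
| summer | 6.00 | 3.8 | 94.1 |
| summer | 8.00 | 8.4 | 92.4 |
| summer | 12.0 | 11.7 | 87.0 |
| summer | 15.0 | 14.9 | 83.5 |

(each reading ± 1 percentage point)

- factor on the rate of making product when 30 % of the starting material are converted if precatalyst is charged twice over
- factor on the rate when 30 % of the starting material are converted if precatalyst is charged at 20 mol% instead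

Take the time scales from shortest to longest. First comes an induction period: the midnight flask shows 0.6 % product at 1.33 min but 11.5 % at 6.00 min. The product then climbs nearly straight, so the last reading of each run gives a mean rate r, 0.200 mM min⁻¹ for midnight and 0.0993 mM min⁻¹ for summer. At those rates, 30 % conversion lies at 15.0 min in the midnight flask and 30.2 min in the summer flask, both later than the last readings, so the estimate extrapolates. The midnight reading at 1.33 min, still inside that lag, comes earlier than the 15.0 min.

The quantity to carry is the order in charged precatalyst n, the logarithm of the rate ratio over the logarithm of the loading ratio: 0.977, a reading that carries the scatter of the two runs. My reckoning raises each loading ratio to n, which gives 1.97 for doubling and 4.49 at 20 mol%.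

The forecast gives 1.95 (1.6 to 2.25) and 4.3 (2.7 to 5.6); its 4.3 is lower than my 4.49. In its words: “I shade the estimate down and skew the range low”.

The simulation gives 1.99 and 4.53.

    catalyst intermediate B → catalyst intermediate C (k = 0.0510 s⁻¹)
    2 free catalyst → spent catalyst (k = 25.0 M⁻¹ s⁻¹)
    catalyst intermediate D ⇌ free catalyst + product (K = 0.0140 M, k = 0.0180 s⁻¹)
    precatalyst → free catalyst (k = 0.0240 s⁻¹)
    reagent + free catalyst → catalyst intermediate A (k = 9.80 M⁻¹ s⁻¹)
    starting material + catalyst intermediate C → catalyst intermediate D (k = 170 M⁻¹ s⁻¹)
    catalyst intermediate A ⇌ released group + catalyst intermediate B (K = 0.0150 M, k = 0.0570 s⁻¹)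

Put back into the definition of n, the simulated factors give 0.993 for doubling this flask and 0.982 for the flask at 20 mol%, against the 0.977 read from the two runs. The rate of this flask at 30 % conversion is held down in part by the step in which two free catalyst turn into spent catalyst. The same flask run without that step makes product at 1.26 times the actual rate at that conversion.

(All runs were computed for substances that don't exist, noise included.)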